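**Strategy.** Ring C is cut as a formal [4+2] union: C2–C3 is an aldol bond and O1–C8a an aryl ether bond, because C2 is at once the carbinol carbon β to the C4 ketone and, through O1, the partner of C8a, which lies ortho to the C4 acyl group of ring A. In one flask a catalytic asymmetric Mukaiyama aldol sets C2 and fluoride then closes ring C by SNAr, the aldehyde oxygen becoming O1. The precursors are a ring B benzaldehyde carrying the geranyl group and the enol silane of an ortho-fluoroacetophenone carrying the prenyl group, an arene-based Danishefsky-diene surrogate with C8a–F as leaving group; all phenols are MOM ethers.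

Key step: step 8

Assumption (availability): 5-fluororesorcinol, 4-bromo-2-iodophenol, geranyl bromide and N-tosyl-(R)-tryptophan are taken as purchasable.
Assumption (chemistry): the oxazaborolidinone is taken to follow its accepted π-stacking model, in which the (S)-tryptophan series leaves the Re face of an aryl aldehyde open; the (R)-tryptophan series is therefore specified, and its antipode would be used without other change if the sense proved opposite on this substrate pair.

**Route**

Step 1
Reactants: 1 5-fluorobenzene-1,3-diol (5-fluororesorcinol); 2 chloromethyl methyl ether (MOMCl)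
Product: 3 1-fluoro-3,5-bis(methoxymethoxy)benzene
Conditions: MOMCl (2.5 equiv), iPr2NEt, CH2Cl2, 0 °C to rt
Reagents that add atoms: chloromethyl methyl ether, COCCl
Why: Williamson-type O-alkylation of both phenols by the reactive α-chloro ether should give the base-stable, ortho-directing MOM ethers; no stereocentre is involved.

Step 2
Reactants: 3 1-fluoro-3,5-bis(methoxymethoxy)benzene; 4 1-bromo-3-methylbut-2-ene (prenyl bromide)
Product: 6 5-fluoro-1,3-bis(methoxymethoxy)-2-(3-methylbut-2-en-1-yl)benzene, via aryllithium 5 (not isolated)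
Conditions: n-BuLi, THF, −78 to −40 °C; CuBr·SMe2 (10 mol%), prenyl bromide, −78 °C to rt
Reagents that add atoms: prenyl bromide, CC(C)=CCBr
Why: Directed ortho-metalation should occur at the C–H flanked by the two MOM ethers (cooperative complex-induced proximity) rather than next to fluorine, and aryllithium 5, which is meta to fluorine and so not prone to LiF loss, is allylated under copper catalysis at the primary carbon of prenyl bromide (SN2), placing the prenyl group on the future C6.

Step 3
Reactants: 6 5-fluoro-1,3-bis(methoxymethoxy)-2-(3-methylbut-2-en-1-yl)benzene; 7 N-methoxy-N-methylacetamide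
Product: 9 1-[6-fluoro-2,4-bis(methoxymethoxy)-3-(3-methylbut-2-en-1-yl)phenyl]ethan-1-one, via aryllithium 8 (not isolated)
Conditions: n-BuLi, THF, −78 °C; N-methoxy-N-methylacetamide, −78 °C; sat. aq. NH4Cl, −78 °C to rt
Reagents that add atoms: N-methoxy-N-methylacetamide, CC(=O)N(C)OC
Why: A second directed ortho-metalation at one of the two equivalent C–H positions, each acidified by an adjacent fluorine and MOM ether, should give aryllithium 8, which is kept at −78 °C to avoid LiF loss and is acylated by the Weinreb amide, whose chelated tetrahedral adduct stops at the ketone stage.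

Step 4
Reactants: 9 1-[6-fluoro-2,4-bis(methoxymethoxy)-3-(3-methylbut-2-en-1-yl)phenyl]ethan-1-one; 10 chlorotrimethylsilane
Product: 12 {1-[6-fluoro-2,4-bis(methoxymethoxy)-3-(3-methylbut-2-en-1-yl)phenyl]ethenyl}oxy(trimethyl)silane, via lithium enolate 11 (not isolated)
Conditions: LiN(SiMe3)2, THF, −78 °C; Me3SiCl, −78 to 0 °C; pentane, filtration under argon, used crude
Reagents that add atoms: chlorotrimethylsilane, C[Si](C)(C)Cl
Why: Kinetic enolisation of the methyl ketone (its only enolisable position) and O-silylation should give the enol silane, the amide base avoiding a Lewis-acidic silyl triflate that could cleave the MOM ethers.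

Step 5
Reactants: 13 4-bromo-2-iodophenol; 2 chloromethyl methyl ether (MOMCl)
Product: 14 4-bromo-2-iodo-1-(methoxymethoxy)benzene
Conditions: MOMCl (1.3 equiv), iPr2NEt, CH2Cl2, 0 °C to rt
Reagents that add atoms: chloromethyl methyl ether, COCCl
Why: Williamson-type O-alkylation of the phenol gives the MOM ether that survives the organometallic steps and the fluoride of the key step.

Step 6
Reactants: 14 4-bromo-2-iodo-1-(methoxymethoxy)benzene; 15 (2E)-1-bromo-3,7-dimethylocta-2,6-diene (geranyl bromide)
Product: 17 4-bromo-2-[(2E)-3,7-dimethylocta-2,6-dien-1-yl]-1-(methoxymethoxy)benzene, via arylmagnesium chloride 16 (not isolated)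
Conditions: iPrMgCl·LiCl (1.05 equiv), THF, −20 °C; CuBr·SMe2 (10 mol%), geranyl bromide, −20 °C to rt
Reagents that add atoms: geranyl bromide, CC(C)=CCC/C(C)=C/CBr
Why: Iodine–magnesium exchange is far faster than bromine–magnesium exchange, so the Grignard reagent should form only at the carbon ortho to the MOM ether, and copper-catalysed allylic substitution at the primary carbon of geranyl bromide (SN2) keeps the E-alkene.

Step 7
Reactants: 17 4-bromo-2-[(2E)-3,7-dimethylocta-2,6-dien-1-yl]-1-(methoxymethoxy)benzene; 18 N,N-dimethylformamide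
Product: 20 3-[(2E)-3,7-dimethylocta-2,6-dien-1-yl]-4-(methoxymethoxy)benzaldehyde, via aryllithium 19 (not isolated)
Conditions: n-BuLi, THF, −78 °C; DMF, −78 to 0 °C; sat. aq. NH4Cl
Reagents that add atoms: N,N-dimethylformamide, CN(C)C=O
Why: Bromine–lithium exchange at −78 °C followed by formylation of the aryllithium with DMF (Bouveault aldehyde synthesis) should give the ring B aldehyde.

Step 8
Reactants: 12 {1-[6-fluoro-2,4-bis(methoxymethoxy)-3-(3-methylbut-2-en-1-yl)phenyl]ethenyl}oxy(trimethyl)silane; 20 3-[(2E)-3,7-dimethylocta-2,6-dien-1-yl]-4-(methoxymethoxy)benzaldehyde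
Product: 22 (2S)-2-{3-[(2E)-3,7-dimethylocta-2,6-dien-1-yl]-4-(methoxymethoxy)phenyl}-5,7-bis(methoxymethoxy)-6-(3-methylbut-2-en-1-yl)-2,3-dihydro-4H-chromen-4-one, via silyl ether 21 (not isolated)
Conditions: 12 (1.1 equiv), (4R)-2-butyl-4-(1H-indol-3-ylmethyl)-3-(4-methylphenylsulfonyl)-1,3,2-oxazaborolidin-5-one (20 mol%, made in situ from N-tosyl-(R)-tryptophan and n-BuB(OH)2), EtCN, −78 °C; then Bu4N[Ph3SiF2] (0.5 equiv), THF, −78 to 0 °C, same flask
Reagents that add atoms: none
Why: The boron Lewis acid binds the formyl oxygen of 20 and the terminal CH2 of enol silane 12 adds through an open Mukaiyama transition state to form C2–C3, silyl transfer giving β-silyloxy ketone 21; fluoride then unmasks the C2 alkoxide, which attacks C8a by addition–elimination (SNAr) and expels fluoride to form O1–C8a, the fluoride set free carrying on the desilylation. The closest known reaction type is the Mukaiyama aldol/cyclisation annulation of aldehydes with Danishefsky-type dienes to 2,3-dihydro-4H-pyran-4-ones, here with the C8a–F bond of an arene in the role of the leaving alkoxy group, joined to the fluoride-catalysed etherification of silyl ethers with activated aryl fluorides. Ring C is closed in a 6-exo-trig mode at the aromatic carbon through a Meisenheimer intermediate stabilised by the C4 carbonyl. The C2 stereocentre is set by the catalyst: π-stacking of the indole over the boron-bound formyl group should shield the Re face, so that attack on the Si face gives the (S)-carbinol, and because the C2–O bond is not touched in the ring closure this becomes (2S) in 22. The step needs ring closure to outrun retro-aldol cleavage and E1cB loss of silanolate, which the low temperature, the ortho-acyl activation of C8a–F (the two MOM ethers stand meta to it and do not deactivate it) and the substoichiometric fluoride are meant to secure, while MOM protection of all three phenols keeps any phenoxide from deactivating ring A.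

Step 9
Reactants: 22 (2S)-2-{3-[(2E)-3,7-dimethylocta-2,6-dien-1-yl]-4-(methoxymethoxy)phenyl}-5,7-bis(methoxymethoxy)-6-(3-methylbut-2-en-1-yl)-2,3-dihydro-4H-chromen-4-one
Product: 23 (2S)-2-{3-[(2E)-3,7-dimethylocta-2,6-dien-1-yl]-4-hydroxyphenyl}-5,7-dihydroxy-6-(3-methylbut-2-en-1-yl)-2,3-dihydro-4H-chromen-4-one
Conditions: HCl (3 M aq.), MeOH, 40 °C
Reagents that add atoms: none
Why: Acid-catalysed acetal methanolysis should remove the three MOM ethers, the C2 stereocentre not being epimerisable under mild acid and the trisubstituted alkenes being expected to tolerate dilute HCl at this temperature.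

**Compound list**

1 | 5-fluorobenzene-1,3-diol (5-fluororesorcinol) | Oc1cc(O)cc(F)c1 | starting material
2 | chloromethyl methyl ether (MOMCl) | COCCl | starting material
3 | 1-fluoro-3,5-bis(methoxymethoxy)benzene | COCOc1cc(F)cc(OCOC)c1 | intermediate
4 | 1-bromo-3-methylbut-2-ene (prenyl bromide) | CC(C)=CCBr | starting material
5 | [4-fluoro-2,6-bis(methoxymethoxy)phenyl]lithium (not isolated) | [Li]c1c(OCOC)cc(F)cc1OCOC | intermediate
6 | 5-fluoro-1,3-bis(methoxymethoxy)-2-(3-methylbut-2-en-1-yl)benzene | COCOc1cc(F)cc(OCOC)c1CC=C(C)C | intermediate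
7 | N-methoxy-N-methylacetamide | CC(=O)N(C)OC | starting material
8 | [6-fluoro-2,4-bis(methoxymethoxy)-3-(3-methylbut-2-en-1-yl)phenyl]lithium (not isolated) | [Li]c1c(F)cc(OCOC)c(CC=C(C)C)c1OCOC | intermediate
9 | 1-[6-fluoro-2,4-bis(methoxymethoxy)-3-(3-methylbut-2-en-1-yl)phenyl]ethan-1-one | CC(=O)c1c(F)cc(OCOC)c(CC=C(C)C)c1OCOC | intermediate
10 | chlorotrimethylsilane | C[Si](C)(C)Cl | starting material
11 | lithium 1-[6-fluoro-2,4-bis(methoxymethoxy)-3-(3-methylbut-2-en-1-yl)phenyl]ethen-1-olate (not isolated) | [Li]OC(=C)c1c(F)cc(OCOC)c(CC=C(C)C)c1OCOC | intermediate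
12 | {1-[6-fluoro-2,4-bis(methoxymethoxy)-3-(3-methylbut-2-en-1-yl)phenyl]ethenyl}oxy(trimethyl)silane | C=C(O[Si](C)(C)C)c1c(F)cc(OCOC)c(CC=C(C)C)c1OCOC | intermediate
13 | 4-bromo-2-iodophenol | Oc1ccc(Br)cc1I | starting material
14 | 4-bromo-2-iodo-1-(methoxymethoxy)benzene | COCOc1ccc(Br)cc1I | intermediate
15 | (2E)-1-bromo-3,7-dimethylocta-2,6-diene (geranyl bromide) | CC(C)=CCC/C(C)=C/CBr | starting material
16 | [5-bromo-2-(methoxymethoxy)phenyl]magnesium chloride, as its LiCl complex (not isolated) | Cl[Mg]c1cc(Br)ccc1OCOC | intermediate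
17 | 4-bromo-2-[(2E)-3,7-dimethylocta-2,6-dien-1-yl]-1-(methoxymethoxy)benzene | CC(C)=CCC/C(C)=C/Cc1cc(Br)ccc1OCOC | intermediate
18 | N,N-dimethylformamide | CN(C)C=O | starting material
19 | {3-[(2E)-3,7-dimethylocta-2,6-dien-1-yl]-4-(methoxymethoxy)phenyl}lithium (not isolated) | CC(C)=CCC/C(C)=C/Cc1cc([Li])ccc1OCOC | intermediate
20 | 3-[(2E)-3,7-dimethylocta-2,6-dien-1-yl]-4-(methoxymethoxy)benzaldehyde | CC(C)=CCC/C(C)=C/Cc1cc(C=O)ccc1OCOC | intermediate
21 | (3S)-3-{3-[(2E)-3,7-dimethylocta-2,6-dien-1-yl]-4-(methoxymethoxy)phenyl}-1-[6-fluoro-2,4-bis(methoxymethoxy)-3-(3-methylbut-2-en-1-yl)phenyl]-3-(trimethylsilyloxy)propan-1-one (not isolated) | CC(C)=CCC/C(C)=C/Cc1cc([C@H](CC(=O)c2c(F)cc(OCOC)c(CC=C(C)C)c2OCOC)O[Si](C)(C)C)ccc1OCOC | intermediate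
22 | (2S)-2-{3-[(2E)-3,7-dimethylocta-2,6-dien-1-yl]-4-(methoxymethoxy)phenyl}-5,7-bis(methoxymethoxy)-6-(3-methylbut-2-en-1-yl)-2,3-dihydro-4H-chromen-4-one | CC(C)=CCC/C(C)=C/Cc1cc([C@@H]2CC(=O)c3c(cc(OCOC)c(CC=C(C)C)c3OCOC)O2)ccc1OCOC | intermediate
23 | (2S)-2-{3-[(2E)-3,7-dimethylocta-2,6-dien-1-yl]-4-hydroxyphenyl}-5,7-dihydroxy-6-(3-methylbut-2-en-1-yl)-2,3-dihydro-4H-chromen-4-one | CC(C)=CCC/C(C)=C/Cc1cc([C@@H]2CC(=O)c3c(cc(O)c(CC=C(C)C)c3O)O2)ccc1O | target

**Count and risks**

Total step count: 9. Longest linear sequence: 6 steps (steps 1, 2, 3, 4, 8, 9).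

Steps most likely to fail:

1. Step 8. The C2 alkoxide may undergo retro-aldol cleavage before it closes the ring, eroding enantiopurity; silanolate may be lost by E1cB elimination; facial control with this hindered enol silane may be weak; and fluoride may open the product by enolisation at C3. Fallback: the same two bonds would be made in two separate operations, setting out from 12 and 20. A Lewis-base-catalysed Mukaiyama aldol (SiCl4, 5 mol% of the (S,S)-bisphosphoramide N,N'-pentane-1,5-diylbis(N,3,5-trimethyl-3,5-dihydro-4H-dinaphtho[2,1-d:1',2'-f][1,3,2]diazaphosphepin-4-amine 4-oxide), C51H52N6O2P2, the antipode chosen for Si-face addition, iPr2NEt, CH2Cl2, −78 °C; aq. KF/KH2PO4 work-up) should give the free (S)-β-hydroxy ketone F1. F1 is purified and its enantiopurity checked, and the ring is then closed as the sodium alkoxide (NaH, THF, −20 to 0 °C, intramolecular SNAr), coming back to the route at 22.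

2. Step 3. Aryllithium 8 may lose LiF to an aryne on any warming, n-BuLi may deprotonate the benzylic-allylic CH2 of the prenyl group instead of the ring, and the aryllithium may enolise the Weinreb amide instead of adding to it. Fallback: a route without aryl metalation, setting out from 1. Friedel–Crafts acylation (AcOH, BF3·OEt2, 80 °C) at the ring carbon para to one hydroxyl and ortho to fluorine should give 1-(2-fluoro-4,6-dihydroxyphenyl)ethan-1-one F2. C-prenylation of its phenoxide at the carbon between the two hydroxyls (prenyl bromide, 10% aq. KOH, 0 °C) should give 1-[6-fluoro-2,4-dihydroxy-3-(3-methylbut-2-en-1-yl)phenyl]ethan-1-one F3. Bis-MOM protection (MOMCl, NaH, DMF, 0 °C) comes back to the route at 9.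

3. Step 9. Acid may promote cyclisation of the prenyl or geranyl chain onto a neighbouring phenol (chroman formation) or addition of HCl or MeOH to the trisubstituted alkenes. Fallback: a non-protic exchange of protecting groups, setting out from 22. Et3SiOSO2CF3 with 2,2'-bipyridyl (CH2Cl2, 0 °C) should convert the aryl MOM ethers into the tris(triethylsilyl) ether of the target, F4. Buffered fluoride (Et3N·3HF, THF, 0 °C) then frees the phenols and comes back to the route at 23.

Further compounds
F1 | step 8 | (3S)-3-{3-[(2E)-3,7-dimethylocta-2,6-dien-1-yl]-4-(methoxymethoxy)phenyl}-1-[6-fluoro-2,4-bis(methoxymethoxy)-3-(3-methylbut-2-en-1-yl)phenyl]-3-hydroxypropan-1-one | CC(C)=CCC/C(C)=C/Cc1cc([C@H](CC(=O)c2c(F)cc(OCOC)c(CC=C(C)C)c2OCOC)O)ccc1OCOC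
F2 | step 3 | 1-(2-fluoro-4,6-dihydroxyphenyl)ethan-1-one | CC(=O)c1c(F)cc(O)cc1O
F3 | step 3 | 1-[6-fluoro-2,4-dihydroxy-3-(3-methylbut-2-en-1-yl)phenyl]ethan-1-one | CC(=O)c1c(F)cc(O)c(CC=C(C)C)c1O
F4 | step 9 | (2S)-2-{3-[(2E)-3,7-dimethylocta-2,6-dien-1-yl]-4-(triethylsilyloxy)phenyl}-6-(3-methylbut-2-en-1-yl)-5,7-bis(triethylsilyloxy)-2,3-dihydro-4H-chromen-4-one | CC(C)=CCC/C(C)=C/Cc1cc([C@@H]2CC(=O)c3c(cc(O[Si](CC)(CC)CC)c(CC=C(C)C)c3O[Si](CC)(CC)CC)O2)ccc1O[Si](CC)(CC)CC
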